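- Every complex charged stays in some form of the complex, and each exchange takes up one incoming ligand and releases one leaving ligand. The forms therefore add up to the charge, and the ligand concentrations follow from the forms.

| flask | starting complex | incoming ligand | leaving ligand | remark | time |
|---|---|---|---|---|---|
| dawn | 12 mM | 14 mM | 60 mM | run made earlier |  |
| summer | 12 mM | 22 mM | 60 mM | run made earlier |  |
| autumn | 12 mM | 53 mM | 60 mM | run made earlier |  |
| maple | 12 mM | 12.0 mM | 60.0 mM |  | 80 min |
| birch | 12 mM | 30.0 mM | 60.0 mM |  | 80 min |
| elm | 12 mM | 48.0 mM | 60.0 mM |  | 80 min |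

| run | time / min | complex with two exchanged / % | complex with four exchanged / % | starting complex / % |
|---|---|---|---|---|
| dawn | 8.00 | 0 | 0 | 93.7 |
| dawn | 15.0 | 0 | 0 | 91.3 |
| dawn | 25.0 | 1.1 | 0 | 89.4 |
| dawn | 30.0 | 0 | 0.7 | 88.9 |
| dawn | 40.0 | 1.0 | 0 | 87.4 |
| summer | 3.00 | 0.4 | 0 | 95.9 |
| summer | 6.00 | 0.5 | 0.1 | 93.2 |
| summer | 12.0 | 0.7 | 0 | 89.2 |
| summer | 20.0 | 0.7 | 0 | 85.6 |
| summer | 40.0 | 2.2 | 0.4 | 80.1 |
| autumn | 3.00 | 0.2 | 0 | 90.6 |
| autumn | 6.00 | 0.6 | 0.6 | 84.0 |
| autumn | 12.0 | 1.2 | 0 | 75.8 |
| autumn | 20.0 | 3.4 | 0 | 67.7 |
| autumn | 40.0 | 8.0 | 0 | 60.5 |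

(each reading ± 0.5 percentage points)



1. amount of complex with two exchanged at the end, in percent of the starting complex charged, for each flask in turn (maple, birch, elm)

- In the autumn run, starting complex falls at 0.0313 min⁻¹ of the charge over the first 3.00 min, while complex with two exchanged climbs at 0.00230 min⁻¹ between 20.0 min and 40.0 min, so the early fall is faster than the later climb.
- Between those later times, starting complex falls at 0.00360 min⁻¹, so these two net rates have drifted close, and I treat the first step as a pre-equilibrium that passes on what the next step draws off.
- At 40.0 min in the autumn run, the balance of the three read forms leaves 31.5% unseen, which I count as complex with one exchanged, setting aside any complex with three exchanged. The ligand count then gives 47.3 mM of incoming ligand and 65.7 mM of leaving ligand.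
- My exchange quotient, [complex with one exchanged][leaving ligand] / ([starting complex][incoming ligand]), reads 0.723 in the autumn run.
- Solving the balance of the first step by itself with this quotient gives estimated hidden shares of 11.2% in maple, 23.8% in birch and 33.2% in elm.
- I scale the autumn reading of complex with two exchanged by hidden share, [incoming ligand] and time. This gives 1.28% for maple, 6.94% for birch and 15.7% for elm.
- The forecast gives 1.3%, 6.5% and 13.5%, with a quotient of 0.66, and says of the first step “so it is a fast pre-equilibrium”. For elm, my figure stands higher than the forecast's.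
- The flasks give 1.50%, 6.10% and 10.5%, and the forecast holds within its margin.

    starting complex + incoming ligand ⇌ leaving ligand + complex with one exchanged (K = 0.740, k = 0.650 M⁻¹ min⁻¹)
    complex with one exchanged + incoming ligand ⇌ leaving ligand + complex with two exchanged (K = 3.00, k = 0.280 M⁻¹ min⁻¹)
    complex with two exchanged + incoming ligand ⇌ leaving ligand + complex with three exchanged (K = 2.50, k = 0.640 M⁻¹ min⁻¹)
    complex with three exchanged + incoming ligand ⇌ leaving ligand + complex with four exchanged (K = 0.410, k = 0.0430 M⁻¹ min⁻¹)

- In maple at the end, the first step has a relaxation half-life of 10.1 min, shorter than the 76.9 min of the step from complex with one exchanged to complex with two exchanged, and at 11.2 min the forward rate of the first step uses incoming ligand 36 times as fast as that of the second. Against the 0.723 carried from the autumn run, the exchange quotient from the amounts at 80.0 min is 0.717 in maple and 0.700 in birch.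

(The runs are calculated for an exercise, and the scatter is random.)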